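**Retrosynthetic overview**

1. Target 21 ⇐ benzyl-protected 8-bromo dimer 20 by global hydrogenolysis. The interflavan bond C4(upper)–C6(lower) ⇐ Friedel–Crafts capture of the flavan-4-yl cation from 19 by the C8-brominated tri-O-benzyl epiafzelechin 14 (biosynthesis-like union, last skeletal bond).
2. Pyran ring of the lower unit (O1–C2–C3–C4–C4a–C8a) ⇐ one-carbon ring expansion of the cis-2-aryl-3-(hydroxymethyl)-2,3-dihydrobenzofuran 10: the ring A carbon moves from C3 to the exocyclic CH2 (which becomes C4) and a trifluoroacetate oxygen returns to C3 with inversion.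
3. Enabling feature: in the lower unit C4 is an unsubstituted CH2 between the oxygen-bearing C3 and the ring A carbon C4a, and C4a is ortho to O1 and O5 and para to O7. This carbon is therefore an exceptional 1,2-migrating group, and the contracted isomer is a simple dihydrobenzofuranylmethanol.
4. 10 ⇐ ester 9 ⇐ diazo ester 8 by enantioselective dirhodium-carbene C–H insertion (furan ring, C2 and C3 together) ⇐ keto ester 6 ⇐ phenol 4 + 4-(benzyloxy)benzyl chloride 5; 4 ⇐ benzofuran-2,3-dione 3 ⇐ 3,5-bis(benzyloxy)phenol 1 + oxalyl chloride. Upper unit 19 ⇐ flavanone 18 ⇐ chromone 16 + boronic acid 17 (asymmetric conjugate addition).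
5. Ring order: lower ring A and the upper chromone rings are bought; a temporary lactone ring (step 1, opened in step 2) fixes the two-carbon unit ortho to the phenol; lower dihydrofuran ring (step 5) → expanded to the pyran ring (step 7); the two flavan units are joined in step 12.

Key step: step 7

Assumption: the sense of induction of (R)-t-BuPyOx (step 10) is taken as drawn; the mirror-image ligand would be used if a first run showed the opposite sense. The enantiomer of Rh2(PTTL)4 (step 5) is chosen, after a first run, so that 9 is formed as drawn.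

**Route**

Step 1
Reactants: 1 3,5-bis(benzyloxy)phenol
Product: 3 4,6-bis(benzyloxy)-1-benzofuran-2,3-dione, via aryl chlorooxalate 2 (not isolated)
Conditions: (COCl)2 (1.2 equiv), Et2O, 0 °C → rt
Reagents that add atoms: oxalyl chloride, O=C(Cl)C(=O)Cl
Why: O-acylation of the phenol followed by intramolecular Friedel–Crafts acylation of the phloroglucinol-type ring (Stollé-type coumarandione synthesis) can close only onto a position ortho to the phenol oxygen, and the two such positions are equivalent, so the two-carbon unit is placed regiospecifically; no stereocentre is formed.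

Step 2
Reactants: 3 4,6-bis(benzyloxy)-1-benzofuran-2,3-dione
Product: 4 methyl 2-[2,4-bis(benzyloxy)-6-hydroxyphenyl]-2-oxoacetate
Conditions: MeOH/CH2Cl2, NaOMe (5 mol %), 0 °C → rt; AcOH quench
Reagents that add atoms: methanol, CO
Why: Methanolysis of the activated aryl ester (lactone) of the α-keto acid should open the five-membered ring to the methyl aryl glyoxylate, which is held open by the hydrogen bond between the freed phenol and the ketone.

Step 3
Reactants: 4 methyl 2-[2,4-bis(benzyloxy)-6-hydroxyphenyl]-2-oxoacetate; 5 4-(benzyloxy)benzyl chloride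
Product: 6 methyl 2-{2,4-bis(benzyloxy)-6-[(4-benzyloxybenzyl)oxy]phenyl}-2-oxoacetate
Conditions: K2CO3, n-Bu4NI (cat.), DMF, rt
Reagents that add atoms: none
Why: Williamson ether synthesis on the only free phenol attaches the future C2 and ring B of the lower unit to the oxygen that becomes O1; no stereocentre is formed.

Step 4
Reactants: 6 methyl 2-{2,4-bis(benzyloxy)-6-[(4-benzyloxybenzyl)oxy]phenyl}-2-oxoacetate
Product: 8 methyl 2-{2,4-bis(benzyloxy)-6-[(4-benzyloxybenzyl)oxy]phenyl}-2-diazoacetate, via tosylhydrazone 7 (not isolated)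
Conditions: TsNHNH2, MeOH/CH2Cl2, 45 °C; then DBU, CH2Cl2, 0 °C → rt
Reagents that add atoms: p-toluenesulfonyl hydrazide, Cc1ccc(cc1)S(=O)(=O)NN
Why: Bamford–Stevens-type diazo synthesis: condensation of the reactive keto ester to its tosylhydrazone and base-induced loss of sulfinate should give the donor–acceptor diazo ester.

Step 5
Reactants: 8 methyl 2-{2,4-bis(benzyloxy)-6-[(4-benzyloxybenzyl)oxy]phenyl}-2-diazoacetate
Product: 9 methyl (2S,3R)-4,6-bis(benzyloxy)-2-[4-(benzyloxy)phenyl]-2,3-dihydro-1-benzofuran-3-carboxylate (2,3-cis)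
Conditions: Rh2(PTTL)4 (dirhodium tetrakis[N-phthaloyl-tert-leucinate], 1 mol %, enantiomer giving (2S,3R)-9), toluene, −60 °C
Reagents that add atoms: none
Why: Intramolecular 1,5-C–H insertion of the dirhodium carbene into an O–CH2–aryl bond closes the dihydrofuran; because the insertion has hydride-transfer character, the CH2 of the 4-(benzyloxy)benzyl ether, whose developing positive charge is stabilised by the para oxygen, should react well ahead of the CH2 of the plain benzyl ether on the other ortho oxygen, and the chiral carboxylate ligands set C2 and C3 together in a concerted insertion that places aryl and ester cis.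

Step 6
Reactants: 9 the cis ester
Product: 10 {(2S,3S)-4,6-bis(benzyloxy)-2-[4-(benzyloxy)phenyl]-2,3-dihydro-1-benzofuran-3-yl}methanol (2,3-cis)
Conditions: i-Bu2AlH (3 equiv), CH2Cl2, −78 → −40 °C
Reagents that add atoms: none
Why: Hydride reduction of the ester at low temperature under non-basic conditions should carry the epimerisable cis C3 centre unchanged into the primary alcohol.

Step 7
Reactants: 10 the cis dihydrobenzofuranylmethanol
Product: 13 (2R,3R)-5,7-bis(benzyloxy)-2-[4-(benzyloxy)phenyl]chroman-3-ol (2,3-cis; tri-O-benzyl (−)-epiafzelechin), via primary trifluoroacetate 11 (not isolated), via chroman-3-yl trifluoroacetate 12 (not isolated)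
Conditions: (CF3CO)2O (1.05 equiv), 2,6-lutidine, CH2Cl2, −20 °C, volatiles removed; then Zn(O2CCF3)2 (20 mol %), MeNO2, 50 °C; then K2CO3 (cat.), MeOH, 0 °C
Reagents that add atoms: trifluoroacetic anhydride, O=C(OC(=O)C(F)(F)F)C(F)(F)F
Why: Proposed new method: acylation gives the primary trifluoroacetate 11, which ionises with anchimeric assistance by the ring A carbon C3a (ortho to O1 and to the 4-benzyloxy group, para to the 6-benzyloxy group) to a spirocyclopropyl arenium (phenonium) ion; return of trifluoroacetate to the CH2 carbon merely regenerates 11, whereas return to C3 cleaves the C3–C3a bond and gives the chroman ester 12, so reversible ionisation under mild Lewis acid catalysis should drain the mixture to the less strained six-membered secondary ester, which methanolysis at the acyl–oxygen bond then converts into the alcohol. The closest known reaction types are the trifluoroacetate-mediated, thermodynamically controlled ring expansion of prolinols to 3-hydroxypiperidines through aziridinium ions and the Wagner–Meerwein ring expansion of benzo-fused cycloalkylmethyl esters by 1,2-aryl shift through phenonium ions. The pyran ring is closed by the 1,2-shift of the aryl carbon from C3 to the exocyclic carbon (3-exo-tet attack of the arene ipso carbon on CH2–O, then opening of the internal cyclopropane bond by the carboxylate), so that this carbon becomes C4 and is inserted between C3 and C4a. C2 is not touched and keeps its configuration, while the new C3–O bond forms anti to the departing aryl carbon (inversion at C3), which converts the 2,3-cis dihydrobenzofuran stereospecifically into the 2,3-cis (2R,3R) flavan-3-ol. The step needs ring expansion to win over return, elimination, O1 participation and migration of the ring B aryl: the first is secured thermodynamically by relief of the eclipsed cis-2,3-disubstituted five-membered ring and by the reversibility of the primary ester, the others by the trioxygenated ring A, whose ipso carbon is by far the best neighbouring group present, by the non-basic medium and by the cis arrangement in 12, which gives the ring B aryl no antiperiplanar path.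

Step 8
Reactants: 13 tri-O-benzyl epiafzelechin
Product: 14 (2R,3R)-5,7-bis(benzyloxy)-2-[4-(benzyloxy)phenyl]-8-bromochroman-3-ol
Conditions: NBS (1.0 equiv), CH2Cl2, −78 → −20 °C
Reagents that add atoms: N-bromosuccinimide, O=C1CCC(=O)N1Br
Why: Electrophilic aromatic bromination should go to C8, the more accessible of the two activated ring A positions (between the ring oxygen and the 7-ether), as is the rule for 5,7-di-O-benzylated flavan-3-ols; the bromine blocks C8 for step 12.

Step 9
Reactants: 15 7-hydroxy-4H-chromen-4-one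
Product: 16 7-(benzyloxy)-4H-chromen-4-one
Conditions: BnBr, K2CO3, acetone, reflux
Reagents that add atoms: benzyl bromide, BrCc1ccccc1
Why: Williamson ether synthesis on the acidic 7-hydroxyl; no stereocentre is formed.

Step 10
Reactants: 16 7-(benzyloxy)-4H-chromen-4-one; 17 [4-(benzyloxy)phenyl]boronic acid
Product: 18 (2S)-7-(benzyloxy)-2-[4-(benzyloxy)phenyl]chroman-4-one
Conditions: Pd(OCOCF3)2 (5 mol %), (R)-t-BuPyOx (6 mol %), NH4PF6, H2O, ClCH2CH2Cl, 60 °C
Reagents that add atoms: none
Why: Palladium-catalysed asymmetric conjugate addition of the arylboronic acid to the chromone (Hayashi–Miyaura-type 1,4-addition), in which the pyridine–oxazoline ligand controls the face of aryl transfer and sets C2 as S.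

Step 11
Reactants: 18 the (2S)-flavanone
Product: 19 (2S,4S)-7-(benzyloxy)-2-[4-(benzyloxy)phenyl]chroman-4-ol (2,4-cis)
Conditions: NaBH4, THF/MeOH, 0 °C
Reagents that add atoms: none
Why: Borohydride reduction by axial attack on the half-chair with equatorial 2-aryl should give mainly the 2,4-cis alcohol (4S); the C4 configuration is of no consequence because this centre is ionised in step 12.

Step 12
Reactants: 14 the 8-bromo epiafzelechin ether; 19 the flavan-4-ol
Product: 20 (2R,3R)-5,7-bis(benzyloxy)-2-[4-(benzyloxy)phenyl]-6-{(2S,4R)-7-(benzyloxy)-2-[4-(benzyloxy)phenyl]chroman-4-yl}-8-bromochroman-3-ol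
Conditions: Bi(OSO2CF3)3 (5 mol %), 4 Å MS, CH2Cl2, −40 → 0 °C
Reagents that add atoms: none
Why: Friedel–Crafts alkylation that copies the presumed biosynthetic capture of a flavan-4-yl cation: the catalyst ionises the doubly activated benzylic alcohol (cation stabilised by O1 and the para 7-ether) while the plain benzyl ethers stay intact, bromine at C8 leaves only C6 free, and pseudo-axial attack on the half-chair cation with equatorial 2-aryl should set C4 as R (2,4-trans).

Step 13
Reactants: 20 the protected bromo-dimer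
Product: 21 (2R,3R)-2-(4-hydroxyphenyl)-6-[(2S,4R)-7-hydroxy-2-(4-hydroxyphenyl)chroman-4-yl]chromane-3,5,7-triol (target)
Conditions: H2 (1 atm), Pd(OH)2/C, Et3N, THF/MeOH, rt
Reagents that add atoms: none
Why: Catalytic hydrogenolysis should cleave the five benzyl ethers and, with Et3N as HBr scavenger, the aryl–bromine bond in one operation without touching any stereocentre.

**Compound list**

1 | 3,5-bis(benzyloxy)phenol | Oc1cc(OCc2ccccc2)cc(OCc2ccccc2)c1 | starting material
2 | 3,5-bis(benzyloxy)phenyl chlorooxoacetate | O=C(Cl)C(=O)Oc1cc(OCc2ccccc2)cc(OCc2ccccc2)c1 | intermediate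
3 | 4,6-bis(benzyloxy)-1-benzofuran-2,3-dione | O=C1Oc2cc(OCc3ccccc3)cc(OCc3ccccc3)c2C1=O | intermediate
4 | methyl 2-[2,4-bis(benzyloxy)-6-hydroxyphenyl]-2-oxoacetate | COC(=O)C(=O)c1c(O)cc(OCc2ccccc2)cc1OCc1ccccc1 | intermediate
5 | 4-(benzyloxy)benzyl chloride | ClCc1ccc(OCc2ccccc2)cc1 | starting material
6 | methyl 2-{2,4-bis(benzyloxy)-6-[(4-benzyloxybenzyl)oxy]phenyl}-2-oxoacetate | COC(=O)C(=O)c1c(OCc2ccc(OCc3ccccc3)cc2)cc(OCc2ccccc2)cc1OCc1ccccc1 | intermediate
7 | N-tosylhydrazone of 6 | COC(=O)C(=NNS(=O)(=O)c1ccc(C)cc1)c1c(OCc2ccc(OCc3ccccc3)cc2)cc(OCc2ccccc2)cc1OCc1ccccc1 | intermediate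
8 | methyl 2-{2,4-bis(benzyloxy)-6-[(4-benzyloxybenzyl)oxy]phenyl}-2-diazoacetate | COC(=O)C(=[N+]=[N-])c1c(OCc2ccc(OCc3ccccc3)cc2)cc(OCc2ccccc2)cc1OCc1ccccc1 | intermediate
9 | methyl (2S,3R)-4,6-bis(benzyloxy)-2-[4-(benzyloxy)phenyl]-2,3-dihydro-1-benzofuran-3-carboxylate (cis) | COC(=O)[C@H](c1c(OCc2ccccc2)cc(OCc2ccccc2)cc1O4)[C@H]4c1ccc(OCc2ccccc2)cc1 | intermediate
10 | {(2S,3S)-4,6-bis(benzyloxy)-2-[4-(benzyloxy)phenyl]-2,3-dihydro-1-benzofuran-3-yl}methanol (cis) | OC[C@H](c1c(OCc2ccccc2)cc(OCc2ccccc2)cc1O4)[C@H]4c1ccc(OCc2ccccc2)cc1 | intermediate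
11 | {(2S,3S)-4,6-bis(benzyloxy)-2-[4-(benzyloxy)phenyl]-2,3-dihydro-1-benzofuran-3-yl}methyl trifluoroacetate | O=C(OC[C@H](c1c(OCc2ccccc2)cc(OCc2ccccc2)cc1O4)[C@H]4c1ccc(OCc2ccccc2)cc1)C(F)(F)F | intermediate
12 | (2R,3R)-5,7-bis(benzyloxy)-2-[4-(benzyloxy)phenyl]chroman-3-yl trifluoroacetate | O=C(O[C@@H]1Cc2c(OCc3ccccc3)cc(OCc3ccccc3)cc2O[C@@H]1c1ccc(OCc2ccccc2)cc1)C(F)(F)F | intermediate
13 | (2R,3R)-5,7-bis(benzyloxy)-2-[4-(benzyloxy)phenyl]chroman-3-ol | O[C@@H]1Cc2c(OCc3ccccc3)cc(OCc3ccccc3)cc2O[C@@H]1c1ccc(OCc2ccccc2)cc1 | intermediate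
14 | (2R,3R)-5,7-bis(benzyloxy)-2-[4-(benzyloxy)phenyl]-8-bromochroman-3-ol | O[C@@H]1Cc2c(OCc3ccccc3)cc(OCc3ccccc3)c(Br)c2O[C@@H]1c1ccc(OCc2ccccc2)cc1 | intermediate
15 | 7-hydroxy-4H-chromen-4-one | O=c1ccoc2cc(O)ccc12 | starting material
16 | 7-(benzyloxy)-4H-chromen-4-one | O=c1ccoc2cc(OCc3ccccc3)ccc12 | intermediate
17 | [4-(benzyloxy)phenyl]boronic acid | OB(O)c1ccc(OCc2ccccc2)cc1 | starting material
18 | (2S)-7-(benzyloxy)-2-[4-(benzyloxy)phenyl]chroman-4-one | O=C1C[C@@H](c2ccc(OCc3ccccc3)cc2)Oc2cc(OCc3ccccc3)ccc12 | intermediate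
19 | (2S,4S)-7-(benzyloxy)-2-[4-(benzyloxy)phenyl]chroman-4-ol (cis) | O[C@H]1C[C@@H](c2ccc(OCc3ccccc3)cc2)Oc2cc(OCc3ccccc3)ccc12 | intermediate
20 | (2R,3R)-5,7-bis(benzyloxy)-2-[4-(benzyloxy)phenyl]-6-{(2S,4R)-7-(benzyloxy)-2-[4-(benzyloxy)phenyl]chroman-4-yl}-8-bromochroman-3-ol | c1ccccc1COc1ccc([C@@H]2C[C@@H](c3c(OCc5ccccc5)c(Br)c4c(c3OCc3ccccc3)C[C@@H](O)[C@@H](c3ccc(OCc5ccccc5)cc3)O4)c3ccc(OCc5ccccc5)cc3O2)cc1 | intermediate
21 | (2R,3R)-2-(4-hydroxyphenyl)-6-[(2S,4R)-7-hydroxy-2-(4-hydroxyphenyl)chroman-4-yl]chromane-3,5,7-triol | Oc1ccc([C@@H]2C[C@@H](c3c(O)cc4c(c3O)C[C@@H](O)[C@@H](c3ccc(O)cc3)O4)c3ccc(O)cc3O2)cc1 | target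

**Step count and risks**

Total step count: 13. Longest linear sequence: 10 steps (steps 1–8, 12 and 13); steps 9–11 form the upper unit in a 3-step branch.

Steps most likely to fail:

1. Step 7 (Proposed new method). The primary trifluoroacetate may ionise too slowly, or return to the CH2 carbon and elimination may outpace equilibration to the six-membered ester. The fallback uses known chemistry, keeps the 1,2-aryl shift but drives it by carbonyl formation, and does not depend on the C3 configuration of the ester; it sets out from 9 and returns at 13. Deprotonation of 9 with KN(SiMe3)2 (THF, −78 °C) and hydroxylation of the enolate with 2-(phenylsulfonyl)-3-phenyloxaziridine on the face opposite to the 2-aryl group should give methyl (2R,3S)-4,6-bis(benzyloxy)-2-[4-(benzyloxy)phenyl]-3-hydroxy-2,3-dihydro-1-benzofuran-3-carboxylate F1; ring opening of the enolate would be a reverse 5-endo process and is disfavoured. LiAlH4 (THF, 0 °C) should reduce it to the diol (2R,3R)-4,6-bis(benzyloxy)-2-[4-(benzyloxy)phenyl]-3-(hydroxymethyl)-2,3-dihydro-1-benzofuran-3-ol F2, and TsCl/pyridine (0 °C) should sulfonylate only the primary hydroxyl to give the mono-p-toluenesulfonate of this diol F3. On warming in THF with LiClO4 and CaCO3, the tosylate should undergo semipinacol rearrangement with migration of the ring A carbon to give (2R)-5,7-bis(benzyloxy)-2-[4-(benzyloxy)phenyl]chroman-3-one F4, and LiBH(s-Bu)3 (THF, −78 °C) should reduce this ketone from the face opposite to the 2-aryl group to the 2,3-cis alcohol 13.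

2. Step 5. The carbene may insert in part into the CH2 of the plain benzyl ether on the other ortho oxygen, and facial or cis selectivity may be eroded because both ortho positions of the donor–acceptor carbene are substituted.

3. Step 12. Attack at the doubly flanked C6 may be sluggish, so that elimination or self-condensation of the ionised flavan-4-ol takes over under the Lewis acid. The fallback replaces acid ionisation of the alcohol by thiophilic activation of a 4-thioether with a stoichiometric silver salt under buffered, non-acidic conditions; it sets out from 19 and returns at 20. Treatment of 19 with thiophenol and BF3·OEt2 (cat., CH2Cl2, −40 °C) should give (2S,4R)-7-(benzyloxy)-2-[4-(benzyloxy)phenyl]-4-(phenylsulfanyl)chromane F5, whose C4 configuration is again of no consequence. Activation of this thioether with AgOSO2CF3 (silver triflate) and 2,6-di-tert-butyl-4-methylpyridine in CH2Cl2 at −40 °C in the presence of 14 should release the same flavan-4-yl cation irreversibly and give 20.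

**Further compounds**

F1 | step 7 | methyl (2R,3S)-4,6-bis(benzyloxy)-2-[4-(benzyloxy)phenyl]-3-hydroxy-2,3-dihydro-1-benzofuran-3-carboxylate | COC(=O)[C@](O)(c1c(OCc2ccccc2)cc(OCc2ccccc2)cc1O4)[C@H]4c1ccc(OCc2ccccc2)cc1
F2 | step 7 | (2R,3R)-4,6-bis(benzyloxy)-2-[4-(benzyloxy)phenyl]-3-(hydroxymethyl)-2,3-dihydro-1-benzofuran-3-ol | OC[C@](O)(c1c(OCc2ccccc2)cc(OCc2ccccc2)cc1O4)[C@H]4c1ccc(OCc2ccccc2)cc1
F3 | step 7 | primary mono-p-toluenesulfonate of F2 | Cc1ccc(cc1)S(=O)(=O)OC[C@](O)(c1c(OCc2ccccc2)cc(OCc2ccccc2)cc1O4)[C@H]4c1ccc(OCc2ccccc2)cc1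
F4 | step 7 | (2R)-5,7-bis(benzyloxy)-2-[4-(benzyloxy)phenyl]chroman-3-one | O=C1Cc2c(OCc3ccccc3)cc(OCc3ccccc3)cc2O[C@@H]1c1ccc(OCc2ccccc2)cc1
F5 | step 12 | (2S,4R)-7-(benzyloxy)-2-[4-(benzyloxy)phenyl]-4-(phenylsulfanyl)chromane | c1ccccc1S[C@@H]1C[C@@H](c2ccc(OCc3ccccc3)cc2)Oc2cc(OCc3ccccc3)ccc12
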